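**Retrosynthetic overview**
1. The target comes from its 3',5'-bis-MOM ether by acid. Rings A and B are bought as arenes. Ring C is the only ring built, and it is built last.
2. Ring C is opened at the O1–C8a bond. It closes by dehydrogenative C–O annulation of an o-hydroxyaryl 2-methoxy-1,3-diketone through a ring-A quinone monoketal, and the phenol that triggers the oxidation returns as 5-OH.
3. The diketone is opened at the C2–C3 bond: crossed Claisen of a ring-A ω-methoxyacetophenone with a ring-B methyl benzoate. The 3-OMe comes in with methoxyacetic acid.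
4. The ring-A ketone comes from ortho-acylation of 2,3,4-trimethoxyphenol, which comes from Dakin-type C–O oxidation of 2,3,4-trimethoxybenzaldehyde.
5. The ring-B ester comes from MOM capping of methyl 3,5-dihydroxy-4-methoxybenzoate.

Assumption: the target SMILES holds no stereocentre, stereogenic axis or stereogenic double bond. The compound is achiral and needs no enantiocontrol. Transient stereocentres in the intermediates are racemic and are erased on aromatisation.

**Route**

Step 1
Reactants: 1 2,3,4-trimethoxybenzaldehyde
Product: 3 2,3,4-trimethoxyphenol, via 2,3,4-trimethoxyphenyl formate 2 (not isolated)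
Conditions: 30% aq H2O2 (1.3 equiv), H2SO4 (cat.), MeOH, rt, 12 h
Reagents that add atoms: hydrogen peroxide, OO
Why: Acid-catalysed Dakin-type (Baeyer–Villiger) oxidation, in which the electron-rich aryl group migrates from carbon to oxygen in the peroxy-hemiacetal to give formate 2, which methanol cleaves in the same flask; no stereocentre is made.

Step 2
Reactants: 3 2,3,4-trimethoxyphenol; 4 methoxyacetic acid
Product: 5 1-(2-hydroxy-3,4,5-trimethoxyphenyl)-2-methoxyethan-1-one
Conditions: BF3·OEt2 (neat, as solvent), 80 °C, 3 h; aq NaOAc work-up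
Reagents that add atoms: none
Why: Friedel–Crafts/Fries-type ortho-acylation of a phenol by a carboxylic acid in BF3·OEt2, where the para position is blocked, C6 is the only free position ortho to OH, the chelated o-hydroxyaryl ketone is the thermodynamic sink, and no OMe lies ortho to the new carbonyl where it could be cleaved.

Step 3
Reactants: 6 methyl 3,5-dihydroxy-4-methoxybenzoate
Product: 7 methyl 4-methoxy-3,5-bis(methoxymethoxy)benzoate
Conditions: MOMCl (2.6 equiv), K2CO3 (4 equiv), acetone, reflux, 4 h
Reagents that add atoms: chloromethyl methyl ether, COCCl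
Why: Williamson-type O-alkylation of both phenoxides by the reactive α-chloro ether; the MOM acetals withstand strong base and trivalent iodine but fall off in acid, so the last step frees them without a separate operation.

Step 4
Reactants: 5 1-(2-hydroxy-3,4,5-trimethoxyphenyl)-2-methoxyethan-1-one; 7 methyl 4-methoxy-3,5-bis(methoxymethoxy)benzoate
Product: 9 1-(2-hydroxy-3,4,5-trimethoxyphenyl)-2-methoxy-3-[4-methoxy-3,5-bis(methoxymethoxy)phenyl]propane-1,3-dione, via dilithium enolate-phenoxide 8 (not isolated)
Conditions: LiN(SiMe3)2 (3.3 equiv), THF, −78 → −10 °C, 1 h; then 7, −10 → 45 °C, 8 h; AcOH, 0 °C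
Reagents that add atoms: none
Why: Crossed Claisen condensation (the intermolecular counterpart of the Baker–Venkataraman transfer), in which the chelated Z-enolate 8 attacks the non-enolisable ester 7 and deprotonation of the 1,3-diketone drives the equilibrium; the new C2 stereocentre is racemic, enolisable and erased in step 5, and the cold AcOH quench avoids cyclodehydration.

Step 5
Reactants: 9 1-(2-hydroxy-3,4,5-trimethoxyphenyl)-2-methoxy-3-[4-methoxy-3,5-bis(methoxymethoxy)phenyl]propane-1,3-dione
Product: 13 5,3',5'-trihydroxy-3,6,7,8,4'-pentamethoxyflavone, via acylquinone monoketal 10 (not isolated), via oxa-Michael adduct 11 (not isolated), via bis-MOM flavone 12 (not isolated)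
Conditions: PhI(OAc)2 (1.0 equiv), MeCN–MeOH 9:1 (0.02 M), 0 °C → rt, 30 min; i-Pr2NEt (3 equiv), 0 °C → rt, 2 h; then 3 M HCl in MeOH (10 equiv), rt, 30 min, then 50 °C, 3 h
Reagents that add atoms: methanol, CO (enters as one of the two ketal OMe groups of 10; one of the two leaves again from 11)
Why: Proposed new method: dearomatisation-relayed dehydrogenative C–O annulation, in which PhI(OAc)2/MeOH oxidises only the electron-rich p-methoxyphenol of ring A (ring B has no free OH, and the keto-form 2-substituted diketone reacts much more slowly with trivalent iodine) to the 2-acylquinone monoketal 10, whose C8a–H carbon is now the β-carbon of a doubly activated enone; the amine base forms the diketone enolate, which can reach C8a only through oxygen (6-endo-trig oxa-Michael, since C-attack would need a four-membered ring) to give 11; anhydrous acid ionises the C8 ketal to what is simply the C8a-protonated arenium ion of 12, so loss of H+ (net loss of MeOH) rearomatises irreversibly, returns the phenol as the chelated 5-OH and keeps 8-OMe (ketalisation at C6 instead of C8 would funnel to the same arene), and the same methanolic HCl then removes both MOM acetals; staging the oxidant before aromatisation keeps the product phenol away from it, and all labile stereocentres vanish to leave an achiral product; the closest known reaction types are PhI(OAc)2/MeOH formation of quinone monoketals, conjugate addition–aromatisation of nucleophiles on quinone monoketals, and (NH4)2Ce(NO3)6-mediated closure of 2-hydroxybenzophenones to xanthones through quinones, but ring C of a flavone has not been closed at O1–C8a in this way.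

**Compound list**
1 | 2,3,4-trimethoxybenzaldehyde | COc1ccc(C=O)c(OC)c1OC | starting material
2 | 2,3,4-trimethoxyphenyl formate | COc1ccc(OC=O)c(OC)c1OC | intermediate
3 | 2,3,4-trimethoxyphenol | COc1ccc(O)c(OC)c1OC | intermediate
4 | methoxyacetic acid | COCC(=O)O | starting material
5 | 1-(2-hydroxy-3,4,5-trimethoxyphenyl)-2-methoxyethan-1-one | COCC(=O)c1cc(OC)c(OC)c(OC)c1O | intermediate
6 | methyl 3,5-dihydroxy-4-methoxybenzoate | COC(=O)c1cc(O)c(OC)c(O)c1 | starting material
7 | methyl 4-methoxy-3,5-bis(methoxymethoxy)benzoate | COCOc1cc(C(=O)OC)cc(OCOC)c1OC | intermediate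
8 | dilithium (Z)-enolate-phenoxide of 5 | [Li+].[Li+].CO/C=C(\[O-])c1cc(OC)c(OC)c(OC)c1[O-] | intermediate
9 | 1-(2-hydroxy-3,4,5-trimethoxyphenyl)-2-methoxy-3-[4-methoxy-3,5-bis(methoxymethoxy)phenyl]propane-1,3-dione (racemic, enolisable C2) | COCOc1cc(C(=O)C(OC)C(=O)c2cc(OC)c(OC)c(OC)c2O)cc(OCOC)c1OC | intermediate
10 | 2-methoxy-1-[4-methoxy-3,5-bis(methoxymethoxy)phenyl]-3-(3,3,4,5-tetramethoxy-6-oxocyclohexa-1,4-dien-1-yl)propane-1,3-dione (racemic) | COCOc1cc(C(=O)C(OC)C(=O)C2=CC(OC)(OC)C(OC)=C(OC)C2=O)cc(OCOC)c1OC | intermediate
11 | 5-hydroxy-3,6,7,8,8-pentamethoxy-2-[4-methoxy-3,5-bis(methoxymethoxy)phenyl]-8,8a-dihydro-4H-chromen-4-one (racemic at C8a, drawn as the 5-enol) | COCOc1cc(C2=C(OC)C(=O)C3=C(O)C(OC)=C(OC)C(OC)(OC)C3O2)cc(OCOC)c1OC | intermediate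
12 | 5-hydroxy-3,6,7,8-tetramethoxy-2-[4-methoxy-3,5-bis(methoxymethoxy)phenyl]-4H-chromen-4-one | COCOc1cc(-c2oc3c(OC)c(OC)c(OC)c(O)c3c(=O)c2OC)cc(OCOC)c1OC | intermediate
13 | 5,3',5'-trihydroxy-3,6,7,8,4'-pentamethoxyflavone (achiral) | COc1c(O)cc(-c2oc3c(OC)c(OC)c(OC)c(O)c3c(=O)c2OC)cc1O | target

**Step count**
Total steps: 5. Longest linear sequence: 4 (steps 1, 2, 4, 5).

**Three steps most likely to fail**

Step 5 (the new annulation). There are three main risks:
- Solvent methanol may win the conjugate addition at C8a over the enolate oxygen.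
- Trivalent iodine may attack the diketone α-carbon instead of the phenol.
- Compound 9 may cyclodehydrate through its phenol before it is oxidised.

The fallback uses known chemistry, a halide-based ring closure in place of the oxidative one. It sets out from 5 and comes back at 12. NBS in MeCN at 0 °C brominates the only free ring position of 5 to give 1-(2-bromo-6-hydroxy-3,4,5-trimethoxyphenyl)-2-methoxyethan-1-one F1. LiN(SiMe3)2 in THF turns it into the dilithium (Z)-enolate-phenoxide of the bromo ketone F2. This condenses with 7 as in step 4 to give 1-(2-bromo-6-hydroxy-3,4,5-trimethoxyphenyl)-2-methoxy-3-[4-methoxy-3,5-bis(methoxymethoxy)phenyl]propane-1,3-dione F3. CuI (10 mol %), 1,10-phenanthroline and K2CO3 in DMF at 110 °C then close O1–C8a by intramolecular Ullmann-type O-arylation of the diketone enolate. This gives 12, which is isolated and freed of its MOM groups with HCl in MeOH as in the last stage of step 5.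

Step 4 (intermolecular Claisen on a hindered α-methoxy enolate with a modestly electrophilic benzoate). The risks are low conversion and retro-Claisen cleavage. The fallback makes the acyl transfer intramolecular. It sets out from 7 (with 5) and comes back at 9. LiOH in THF–H2O, then citric acid to pH 4, gives 4-methoxy-3,5-bis(methoxymethoxy)benzoic acid F4. EDC·HCl and DMAP in CH2Cl2 join it to the phenol of 5 to give 2,3,4-trimethoxy-6-(methoxyacetyl)phenyl 4-methoxy-3,5-bis(methoxymethoxy)benzoate F5. KOt-Bu in THF at 0 °C then moves the aroyl group from oxygen to the α-carbon (Baker–Venkataraman rearrangement) to give 9.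

Step 2 (regiochemistry of the electrophilic acylation). The risk is competing attack at C5, ortho to the 4-OMe group. The fallback replaces electrophilic substitution by directed ortho-metalation. It sets out from 3 and comes back at 5. MOMCl and K2CO3 in acetone give 1,2,3-trimethoxy-4-(methoxymethoxy)benzene F6. n-BuLi and TMEDA in THF at −20 °C lithiate next to the stronger OMOM director to give [3,4,5-trimethoxy-2-(methoxymethoxy)phenyl]lithium F7. N,2-dimethoxy-N-methylacetamide traps it, and an NH4Cl quench gives 2-methoxy-1-[3,4,5-trimethoxy-2-(methoxymethoxy)phenyl]ethan-1-one F8. HCl in MeOH at rt then frees the phenol to give 5.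

**Further compounds**
F1 | step 5 | 1-(2-bromo-6-hydroxy-3,4,5-trimethoxyphenyl)-2-methoxyethan-1-one | COCC(=O)c1c(Br)c(OC)c(OC)c(OC)c1O
F2 | step 5 | dilithium (Z)-enolate-phenoxide of the bromo ketone | [Li+].[Li+].CO/C=C(\[O-])c1c(Br)c(OC)c(OC)c(OC)c1[O-]
F3 | step 5 | 1-(2-bromo-6-hydroxy-3,4,5-trimethoxyphenyl)-2-methoxy-3-[4-methoxy-3,5-bis(methoxymethoxy)phenyl]propane-1,3-dione (racemic) | COCOc1cc(C(=O)C(OC)C(=O)c2c(Br)c(OC)c(OC)c(OC)c2O)cc(OCOC)c1OC
F4 | step 4 | 4-methoxy-3,5-bis(methoxymethoxy)benzoic acid | COCOc1cc(C(=O)O)cc(OCOC)c1OC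
F5 | step 4 | 2,3,4-trimethoxy-6-(methoxyacetyl)phenyl 4-methoxy-3,5-bis(methoxymethoxy)benzoate | COCC(=O)c1cc(OC)c(OC)c(OC)c1OC(=O)c1cc(OCOC)c(OC)c(OCOC)c1
F6 | step 2 | 1,2,3-trimethoxy-4-(methoxymethoxy)benzene | COCOc1ccc(OC)c(OC)c1OC
F7 | step 2 | [3,4,5-trimethoxy-2-(methoxymethoxy)phenyl]lithium | [Li]c1cc(OC)c(OC)c(OC)c1OCOC
F8 | step 2 | 2-methoxy-1-[3,4,5-trimethoxy-2-(methoxymethoxy)phenyl]ethan-1-one | COCC(=O)c1cc(OC)c(OC)c(OC)c1OCOC
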